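Numbering follows the germacranolide convention: ring carbons C1–C10, acrylate carbons C11–C13, C14 is the methyl on C10, C15 the methylene on C4.
Retrosynthetic cuts, in order: the lactone O–C6 bond (after tracing the C5 alcohol back to a C5 ketone); C4–C5 (Nozaki–Hiyama–Kishi ring closure); C7–C8 (2-(alkoxycarbonyl)allylation joining fragment A and fragment B); furanone C2–C3 and O–C3 (Claisen condensation, cyclodehydration); C9–C10 (enolate allylation).
Forward ring order: chiral dioxolanone template, then the 3(2H)-furanone, then the oxygen-bridged ten-membered carbocycle, then the α-methylene-γ-lactone last.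
Enabling feature: in the ten-membered ring C6 is the only enolisable α-carbon of the C5 ketone (C4 is sp2 and carries the exo-methylene) and lies γ to the C12 carboxyl. This 5-oxo acid motif lets a trivalent-iodine umpolung join the enol carbon to the carboxylate oxygen, closing the lactone and creating C6 from a CH2 group.
Stereochemistry: C10 from (S)-lactic acid by self-regeneration of the stereocentre; C8 by catalyst control and C7 by the syn preference of the allylation; C6 by trans ring fusion relayed from C7; C5 by chelation-controlled reduction relayed from C6.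

Key step: step 17

Step 1
Reactants: 1 (S)-lactic acid
Product: 2 (2S,5S)-2-tert-butyl-5-methyl-1,3-dioxolan-4-one
Conditions: pivalaldehyde, TsOH·H2O (cat.), H2SO4 (cat.), pentane, reflux with water separator; crystallisation of the cis isomer
Reagents that add atoms: pivalaldehyde, CC(C)(C)C=O
Why: Acid-catalysed acetalisation of the α-hydroxy acid should give mainly the crystallisable cis-dioxolanone, which stores the lactic acid configuration in the new acetal centre (self-regeneration of stereocentres).

Step 2
Reactants: 2 (2S,5S)-2-tert-butyl-5-methyl-1,3-dioxolan-4-one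
Product: 3 (2S,5R)-5-allyl-2-tert-butyl-5-methyl-1,3-dioxolan-4-one
Conditions: LiN(i-Pr)2, THF, −78 °C; allyl bromide, −78 → −20 °C
Reagents that add atoms: allyl bromide, C=CCBr
Why: The planar lithium enolate should be alkylated anti to the tert-butyl group (enolate alkylation of a chiral dioxolanone), so allyl replaces the original hydrogen with overall retention and sets the quaternary C10 centre.

Step 3
Reactants: 3 (2S,5R)-5-allyl-2-tert-butyl-5-methyl-1,3-dioxolan-4-one
Product: 4 (R)-2-hydroxy-N-methoxy-N,2-dimethylpent-4-enamide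
Conditions: MeNH(OMe)·HCl, AlMe3, CH2Cl2, 0 °C → rt; aq. HCl work-up
Reagents that add atoms: N,O-dimethylhydroxylamine hydrochloride, CNOC.Cl
Why: Aluminium amide aminolysis of the activated acylal ester should open the dioxolanone and release pivalaldehyde, giving the N-methoxy-N-methylamide without touching the quaternary centre.

Step 4
Reactants: 4 (R)-2-hydroxy-N-methoxy-N,2-dimethylpent-4-enamide
Product: 5 (R)-3-hydroxy-3-methylhex-5-en-2-one
Conditions: MeMgBr (3 equiv), THF, −20 → 0 °C; aq. NH4Cl
Reagents that add atoms: methylmagnesium bromide, C[Mg]Br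
Why: After deprotonation of the tertiary alcohol, Grignard addition to the N-methoxy-N-methylamide should stop at the chelated tetrahedral intermediate, so the methyl ketone forms without over-addition.

Step 5
Reactants: 5 (R)-3-hydroxy-3-methylhex-5-en-2-one
Product: 7 (R)-5-acetyl-2-allyl-2-methylfuran-3(2H)-one, via hydroxy diketone ketal 6 (not isolated)
Conditions: LiN(i-Pr)2 (3.2 equiv), THF, −78 °C; methyl 2,2-dimethoxypropanoate, −78 → 0 °C; aq. NH4Cl; crude product, TsOH·H2O (cat.), THF/H2O, 45 °C
Reagents that add atoms: methyl 2,2-dimethoxypropanoate, COC(=O)C(C)(OC)OC; water, O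
Why: Crossed Claisen condensation of the kinetic methyl ketone enolate with a non-enolisable ester should give the α'-hydroxy 1,3-diketone, whose acid-catalysed 5-exo hemiketalisation and dehydration forms the 3(2H)-furanone while the ketal is hydrolysed to the acetyl group.

Step 6
Reactants: 7 (R)-5-acetyl-2-allyl-2-methylfuran-3(2H)-one
Product: 8 1-[(R)-5-allyl-5-methyl-4-oxo-4,5-dihydrofuran-2-yl]vinyl trifluoromethanesulfonate
Conditions: KN(SiMe3)2, THF, −78 °C; PhNTf2, −78 → 0 °C
Reagents that add atoms: N-phenylbis(trifluoromethanesulfonimide), O=S(=O)(N(c1ccccc1)S(=O)(=O)C(F)(F)F)C(F)(F)F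
Why: The acetyl methyl group is the only enolisable position (C10 is quaternary), so kinetic enolate formation and O-sulfonylation should give the terminal enol triflate that later serves as the C4 alkenyl electrophile.

Step 7
Reactants: 8 1-[(R)-5-allyl-5-methyl-4-oxo-4,5-dihydrofuran-2-yl]vinyl trifluoromethanesulfonate
Product: 9 1-[(R)-5-methyl-4-oxo-5-(2-oxoethyl)-4,5-dihydrofuran-2-yl]vinyl trifluoromethanesulfonate (fragment A)
Conditions: OsO4 (cat.), NaIO4, 2,6-lutidine, dioxane/H2O, rt; used at once
Reagents that add atoms: OsO4, O=[Os](=O)(=O)=O; NaIO4 (terminal oxidant), [Na+].[O-]I(=O)(=O)=O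
Why: Lemieux–Johnson oxidation should cleave the electron-rich monosubstituted alkene in preference to the electron-poor enol triflate and the push–pull furanone double bond, unmasking the C8 aldehyde.

Step 8
Reactants: 10 3-[(tert-butyldimethylsilyl)oxy]propanal; 11 tert-butyl acrylate
Product: 12 tert-butyl 5-[(tert-butyldimethylsilyl)oxy]-3-hydroxy-2-methylenepentanoate (racemic)
Conditions: DABCO, dioxane/H2O, rt, several days
Reagents that add atoms: none
Why: Morita–Baylis–Hillman reaction of the acrylate with the aliphatic aldehyde should give the racemic allylic alcohol, whose carbinol centre is erased in the next step.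

Step 9
Reactants: 12 tert-butyl 5-[(tert-butyldimethylsilyl)oxy]-3-hydroxy-2-methylenepentanoate
Product: 13 tert-butyl (Z)-2-(bromomethyl)-5-[(tert-butyldimethylsilyl)oxy]pent-2-enoate (fragment B)
Conditions: NBS, Me2S, CH2Cl2, 0 °C → rt
Reagents that add atoms: N-bromosuccinimide, O=C1CCC(=O)N1Br
Why: Bromide should attack the alkoxysulfonium intermediate with allylic transposition (SN2') to give the thermodynamically preferred trisubstituted alkene with the chain trans to the ester, the geometry needed for syn addition.

Step 10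
Reactants: 9 fragment A aldehyde; 13 fragment B bromide
Product: 14 tert-butyl (3R,4R)-3-[2-(tert-butyldimethylsilyloxy)ethyl]-4-hydroxy-2-methylene-5-[(R)-2-methyl-3-oxo-5-(1-trifluoromethanesulfonyloxyvinyl)-2,3-dihydrofuran-2-yl]pentanoate
Conditions: CrCl2 (10 mol %), chiral carbazole bis(oxazoline) ligand (12 mol %, enantiomer for Si-face addition), Mn powder, TMSCl, i-Pr2NEt (cat.), THF, rt; then citric acid, MeOH
Reagents that add atoms: none
Why: In this catalytic asymmetric Nozaki–Hiyama allylation the allylchromium species keeps the chain cis to its CH2–Cr terminus and should add through a chair transition state to give the syn C7/C8 pair, while the ligand fixes the aldehyde face (C8) because the remote quaternary C10 centre cannot bias it.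

Step 11
Reactants: 14 C8 alcohol
Product: 15 tert-butyl (3R,4R)-3-[2-(tert-butyldimethylsilyloxy)ethyl]-2-methylene-4-(3-methylbutanoyloxy)-5-[(R)-2-methyl-3-oxo-5-(1-trifluoromethanesulfonyloxyvinyl)-2,3-dihydrofuran-2-yl]pentanoate
Conditions: isovaleryl chloride, pyridine, DMAP (cat.), CH2Cl2, 0 °C
Reagents that add atoms: 3-methylbutanoyl chloride, CC(C)CC(=O)Cl
Why: DMAP-catalysed acylation of the secondary alcohol should install the isovalerate before the hydroxyl can lactonise onto the hindered tert-butyl ester.

Step 12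
Reactants: 15 silyl ether
Product: 16 tert-butyl (3R,4R)-3-(2-hydroxyethyl)-2-methylene-4-(3-methylbutanoyloxy)-5-[(R)-2-methyl-3-oxo-5-(1-trifluoromethanesulfonyloxyvinyl)-2,3-dihydrofuran-2-yl]pentanoate
Conditions: HF·pyridine, pyridine, THF, 0 °C
Reagents that add atoms: none
Why: Buffered fluoride should cleave the primary silyl ether selectively, leaving the enol triflate and both esters intact.

Step 13
Reactants: 16 primary alcohol
Product: 17 tert-butyl (3R,4R)-2-methylene-4-(3-methylbutanoyloxy)-5-[(R)-2-methyl-3-oxo-5-(1-trifluoromethanesulfonyloxyvinyl)-2,3-dihydrofuran-2-yl]-3-(2-oxoethyl)pentanoate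
Conditions: Dess–Martin periodinane, CH2Cl2, 0 °C → rt
Reagents that add atoms: none
Why: Dess–Martin oxidation under neutral conditions should give the C5 aldehyde without β-elimination or migration of the acrylate double bond.

Step 14
Reactants: 17 aldehyde enol triflate
Product: 18 tert-butyl (7R,8R,10R)-5-hydroxy-8-(3-methylbutanoyloxy)-1-oxo-3,10-epoxygermacra-2,4(15),11(13)-trien-12-oate (both C5 epimers)
Conditions: CrCl2 (8 equiv), NiCl2 (2 mol %), degassed DMF (2 mM), rt
Reagents that add atoms: none
Why: In this Nozaki–Hiyama–Kishi reaction nickel-catalysed activation of the enol triflate and transmetalation to chromium should give an alkenylchromium species that adds to the aldehyde in preference to the ketone and esters and closes the oxygen-bridged ten-membered carbocycle under high dilution; both C5 epimers are carried on because this centre is oxidised next.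

Step 15
Reactants: 18 macrocyclic allylic alcohol
Product: 19 tert-butyl (7R,8R,10R)-8-(3-methylbutanoyloxy)-1,5-dioxo-3,10-epoxygermacra-2,4(15),11(13)-trien-12-oate
Conditions: Dess–Martin periodinane, CH2Cl2, 0 °C; used without storage
Reagents that add atoms: none
Why: Dess–Martin oxidation of the allylic alcohol should converge both epimers on the cross-conjugated C5 ketone, whose only enolisable α-carbon is C6.

Step 16
Reactants: 19 keto tert-butyl ester
Product: 20 (7R,8R,10R)-8-(3-methylbutanoyloxy)-1,5-dioxo-3,10-epoxygermacra-2,4(15),11(13)-trien-12-oic acid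
Conditions: TFA/CH2Cl2 (1:4), 0 °C
Reagents that add atoms: none
Why: Acidolysis of the tert-butyl ester with loss of isobutene should free the C12 carboxylic acid while the isovalerate and the furanone are stable to TFA.

Step 17
Reactants: 20 keto acid
Product: 22 (6S,7R,8R,10R)-8-(3-methylbutanoyloxy)-1,5-dioxo-3,10-epoxygermacra-2,4(15),11(13)-trien-12,6-olide, via C6 iodanyl ketone 21 (not isolated)
Conditions: PhI(OH)OTs (1.2 equiv), MeCN, 0 °C → rt
Reagents that add atoms: none
Why: The C5 ketone of 20 enolises towards C6 (the only enolisable α-carbon, since C4 is sp2) and the enol attacks the trivalent iodine reagent to give the C6 aryl-λ3-iodanyl ketone 21, in which the formerly nucleophilic carbon has become electrophilic. The C12 carboxyl oxygen then displaces iodobenzene from C6 in an intramolecular substitution that forms the lactone O–C6 bond; the ring is closed in the 5-exo-tet mode. The closest known reaction type is the oxidative lactonisation of 5-oxo carboxylic acids to 5-oxo-4-olides with hydroxy(tosyloxy)iodobenzene. The new C6 stereocentre is controlled by C7 through the ring fusion: the trans-fused γ-lactone (H6 and H7 anti, C5 and C8 on opposite faces) should result because the iodanyl epimers interconvert through the enol before displacement and the α-acyloxy ketone product stays epimerisable at C6 under the acidic conditions. The step needs regioselectivity for C6 and chemoselectivity over the furanone C2 carbon and the alkenes; the substrate secures this because the ketone has a single enolisable position, all three C=C bonds are electron-poor (acrylic acid, exo-methylene enone, acyl-substituted furanone) and the carboxyl is held five atoms from C6.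

Step 18
Reactants: 22 keto lactone
Product: 23 (5R,6S,7R,8R,10R)-5-hydroxy-8-(3-methylbutanoyloxy)-1-oxo-3,10-epoxygermacra-2,4(15),11(13)-trien-12,6-olide (CNP0409337.2)
Conditions: Zn(BH4)2, Et2O/THF, −30 °C; aq. NH4Cl
Reagents that add atoms: none
Why: In this chelation-controlled 1,2-reduction zinc should bridge the C5 carbonyl and the lactone oxygen on C6 so that hydride adds from the face opposite C7 to give the 5,6-anti (5R) allylic alcohol, while the less electrophilic vinylogous-ester carbonyl at C1 and the α-methylene lactone are left untouched.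

Compound list
1 | (S)-lactic acid | C[C@H](O)C(=O)O | starting material
2 | (2S,5S)-2-tert-butyl-5-methyl-1,3-dioxolan-4-one | C[C@@H]1O[C@H](C(C)(C)C)OC1=O | intermediate
3 | (2S,5R)-5-allyl-2-tert-butyl-5-methyl-1,3-dioxolan-4-one | C[C@]1(CC=C)O[C@H](C(C)(C)C)OC1=O | intermediate
4 | (R)-2-hydroxy-N-methoxy-N,2-dimethylpent-4-enamide | C=CC[C@@](C)(O)C(=O)N(C)OC | intermediate
5 | (R)-3-hydroxy-3-methylhex-5-en-2-one | C=CC[C@@](C)(O)C(C)=O | intermediate
6 | (R)-6-hydroxy-2,2-dimethoxy-6-methylnon-8-ene-3,5-dione (not isolated) | C=CC[C@@](C)(O)C(=O)CC(=O)C(C)(OC)OC | intermediate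
7 | (R)-5-acetyl-2-allyl-2-methylfuran-3(2H)-one | C=CC[C@@]1(C)OC(C(C)=O)=CC1=O | intermediate
8 | 1-[(R)-5-allyl-5-methyl-4-oxo-4,5-dihydrofuran-2-yl]vinyl trifluoromethanesulfonate | C=CC[C@@]1(C)OC(C(=C)OS(=O)(=O)C(F)(F)F)=CC1=O | intermediate
9 | 1-[(R)-5-methyl-4-oxo-5-(2-oxoethyl)-4,5-dihydrofuran-2-yl]vinyl trifluoromethanesulfonate (fragment A) | O=CC[C@@]1(C)OC(C(=C)OS(=O)(=O)C(F)(F)F)=CC1=O | intermediate
10 | 3-[(tert-butyldimethylsilyl)oxy]propanal | O=CCCO[Si](C)(C)C(C)(C)C | starting material
11 | tert-butyl acrylate | C=CC(=O)OC(C)(C)C | starting material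
12 | tert-butyl 5-[(tert-butyldimethylsilyl)oxy]-3-hydroxy-2-methylenepentanoate (racemic) | C=C(C(=O)OC(C)(C)C)C(O)CCO[Si](C)(C)C(C)(C)C | intermediate
13 | tert-butyl (Z)-2-(bromomethyl)-5-[(tert-butyldimethylsilyl)oxy]pent-2-enoate (fragment B) | BrC/C(C(=O)OC(C)(C)C)=C\CCO[Si](C)(C)C(C)(C)C | intermediate
14 | (7R,8R,10R) seco alcohol: C8 OH, C5 OTBS, C12 tert-butyl ester, C4 enol triflate | CC(C)(C)[Si](C)(C)OCC[C@H](C(=C)C(=O)OC(C)(C)C)[C@H](O)C[C@@]1(C)OC(C(=C)OS(=O)(=O)C(F)(F)F)=CC1=O | intermediate
15 | (7R,8R,10R) seco isovalerate: C8 O-isovaleryl, C5 OTBS | CC(C)(C)[Si](C)(C)OCC[C@H](C(=C)C(=O)OC(C)(C)C)[C@H](OC(=O)CC(C)C)C[C@@]1(C)OC(C(=C)OS(=O)(=O)C(F)(F)F)=CC1=O | intermediate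
16 | (7R,8R,10R) seco primary alcohol: C5 OH | OCC[C@H](C(=C)C(=O)OC(C)(C)C)[C@H](OC(=O)CC(C)C)C[C@@]1(C)OC(C(=C)OS(=O)(=O)C(F)(F)F)=CC1=O | intermediate
17 | (7R,8R,10R) seco aldehyde: C5 CHO, C4 enol triflate | O=CC[C@H](C(=C)C(=O)OC(C)(C)C)[C@H](OC(=O)CC(C)C)C[C@@]1(C)OC(C(=C)OS(=O)(=O)C(F)(F)F)=CC1=O | intermediate
18 | tert-butyl (7R,8R,10R)-5-hydroxy-8-(3-methylbutanoyloxy)-1-oxo-3,10-epoxygermacra-2,4(15),11(13)-trien-12-oate (C5 epimers) | C=C(C(=O)OC(C)(C)C)[C@H]1CC(O)C(=C)C2=CC(=O)[C@](C)(O2)C[C@H]1OC(=O)CC(C)C | intermediate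
19 | tert-butyl (7R,8R,10R)-8-(3-methylbutanoyloxy)-1,5-dioxo-3,10-epoxygermacra-2,4(15),11(13)-trien-12-oate | C=C(C(=O)OC(C)(C)C)[C@H]1CC(=O)C(=C)C2=CC(=O)[C@](C)(O2)C[C@H]1OC(=O)CC(C)C | intermediate
20 | (7R,8R,10R)-8-(3-methylbutanoyloxy)-1,5-dioxo-3,10-epoxygermacra-2,4(15),11(13)-trien-12-oic acid | C=C(C(=O)O)[C@H]1CC(=O)C(=C)C2=CC(=O)[C@](C)(O2)C[C@H]1OC(=O)CC(C)C | intermediate
21 | C6 phenyl(tosyloxy)-λ3-iodanyl derivative of 20 (C6 epimers, not isolated) | C=C(C(=O)O)[C@H]1C(I(c3ccccc3)OS(=O)(=O)c3ccc(C)cc3)C(=O)C(=C)C2=CC(=O)[C@](C)(O2)C[C@H]1OC(=O)CC(C)C | intermediate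
22 | (6S,7R,8R,10R)-8-(3-methylbutanoyloxy)-1,5-dioxo-3,10-epoxygermacra-2,4(15),11(13)-trien-12,6-olide | C=C1C(=O)O[C@H]2[C@H]1[C@H](OC(=O)CC(C)C)C[C@@]1(C)OC(=CC1=O)C(=C)C2=O | intermediate
23 | (5R,6S,7R,8R,10R)-5-hydroxy-8-(3-methylbutanoyloxy)-1-oxo-3,10-epoxygermacra-2,4(15),11(13)-trien-12,6-olide | C=C1C(=O)O[C@H]2[C@H]1[C@H](OC(=O)CC(C)C)C[C@@]1(C)OC(=CC1=O)C(=C)[C@H]2O | target

Total step count: 18. Longest linear sequence: 16 steps (steps 1–7 and 10–18).

Steps most likely to fail

Step 17 (key step): the iodine reagent may attack the nucleophilic C2 position of the furanone in competition with the C5 enol, or ring closure may give the cis-fused lactone without equilibration at C6. Fallback: from 19, kinetic enolisation and silylation (LiN(SiMe3)2, TMSCl, THF, −78 °C) would give the C5 trimethylsilyl dienol ether F1. NBS would convert it into the C6 bromo ketone F2. AgOTf in CH2Cl2 would then promote displacement of bromide by the carbonyl oxygen of the tert-butyl ester with loss of isobutene. This forms the same lactone by a separate halogenation and substitution sequence and returns to 22.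

Step 14: oligomerisation by intermolecular addition may outrun closure of the strained oxygen-bridged ring. Fallback: from 17, NaClO2/NaH2PO4/2-methyl-2-butene would give the C5 carboxylic acid F3. Pd(PPh3)4, Me3SnSnMe3 and LiCl (acid held as its ammonium salt) would exchange the enol triflate for a trimethylstannyl group to give the stannyl acid F4. 1-Chloro-N,N,2-trimethylpropenylamine would give the acid chloride F5. Pd2(dba)3 with tri(2-furyl)phosphine in dilute toluene would then close the ring by intramolecular acylative Stille coupling, which forms C4–C5 directly at the ketone level and returns to 19.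

Step 18: hydride may add to the wrong face of the C5 carbonyl if the macrocycle prevents chelation (poor facial selectivity), or conjugate reduction may compete. Fallback: from 22, a non-chelating reduction (NaBH4, CeCl3, MeOH, −78 °C) would be run deliberately to the 5S alcohol F6. A Mitsunobu reaction with formic acid (PPh3, diisopropyl azodicarboxylate) would invert C5 to give the 5R formate F7. KHCO3 in aqueous MeOH would cleave the formate and return to 23.

Further compounds
F1 | step 17 | C5 trimethylsilyl dienol ether of 19 | C=C(C(=O)OC(C)(C)C)[C@H]1C=C(O[Si](C)(C)C)C(=C)C2=CC(=O)[C@](C)(O2)C[C@H]1OC(=O)CC(C)C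
F2 | step 17 | C6 bromo ketone of 19 (C6 epimers) | C=C(C(=O)OC(C)(C)C)[C@H]1C(Br)C(=O)C(=C)C2=CC(=O)[C@](C)(O2)C[C@H]1OC(=O)CC(C)C
F3 | step 14 | C5 carboxylic acid from 17 (enol triflate retained) | OC(=O)C[C@H](C(=C)C(=O)OC(C)(C)C)[C@H](OC(=O)CC(C)C)C[C@@]1(C)OC(C(=C)OS(=O)(=O)C(F)(F)F)=CC1=O
F4 | step 14 | C4 trimethylstannyl C5 acid | OC(=O)C[C@H](C(=C)C(=O)OC(C)(C)C)[C@H](OC(=O)CC(C)C)C[C@@]1(C)OC(C(=C)[Sn](C)(C)C)=CC1=O
F5 | step 14 | C4 trimethylstannyl C5 acid chloride | ClC(=O)C[C@H](C(=C)C(=O)OC(C)(C)C)[C@H](OC(=O)CC(C)C)C[C@@]1(C)OC(C(=C)[Sn](C)(C)C)=CC1=O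
F6 | step 18 | (5S)-epimer of 23 | C=C1C(=O)O[C@H]2[C@H]1[C@H](OC(=O)CC(C)C)C[C@@]1(C)OC(=CC1=O)C(=C)[C@@H]2O
F7 | step 18 | (5R)-formate of 23 | C=C1C(=O)O[C@H]2[C@H]1[C@H](OC(=O)CC(C)C)C[C@@]1(C)OC(=CC1=O)C(=C)[C@H]2OC=O
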